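**Strategy.** The target is cut at C5–C6: ring B is made by enlarging a cyclopentene, not by cyclisation. The handle is the ring A triad C9 ketone / C5–H / axial C4–OH, in which C4–O is anti to C5–C6; this is what a C4–C5 epoxide leaves behind when a carbon moving over from C9 opens it from the rear. A Lewis acid semipinacol shift of C6 from the C9 carbinol to C5 therefore forms the C5–C6 bond, ring B, the C9 ketone, the C4 alcohol and the C5 configuration in one operation. Its precursor is a cis-fused hydrindene epoxy alcohol (C9–OH syn to the epoxide, C1–OTBS, amide in place).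

Key step: step 13

Remark: locants C1–C9 are those of the target's bicyclo[3.3.1]nonane core (C1 hydroxylated bridgehead, C2 CH2, C3 CHN, C4 CHOH, C5 bridgehead CH, C6 CHOMe, C7/C8 epoxide carbons, C9 ketone) and are kept for the same atoms in every intermediate; α is the face of the five-membered ring that carries the three oxygens, β the other; enone 1 (the D-ribose-derived acetonide) is taken as purchased.

Step 1
Reactants: 1 (3aR,6aR)-2,2-dimethyl-3a,6a-dihydro-4H-cyclopenta[d][1,3]dioxol-4-one; 2 acetonitrile
Product: 3 2-[(3aR,4S,6aR)-4-hydroxy-2,2-dimethyl-3a,6a-dihydro-4H-cyclopenta[d][1,3]dioxol-4-yl]acetonitrile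
Conditions: 2, n-BuLi, THF, −78 °C; then 1, −78 °C
Reagents that add atoms: none
Why: 1,2-Addition of lithioacetonitrile to the enone carbonyl (cyanomethylation of a ketone) should occur on the convex face, anti to the cis-fused dioxolane, which sets C1 with its hydroxyl cis to the C9 and C6 oxygens and places the two-carbon arm (C2 and the later C3) on the β face.

Step 2
Reactants: 3 cyanomethyl carbinol
Product: 4 2-[(3aR,4S,6aR)-4-(tert-butyldimethylsilyloxy)-2,2-dimethyl-3a,6a-dihydro-4H-cyclopenta[d][1,3]dioxol-4-yl]acetonitrile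
Conditions: t-BuMe2SiOTf, 2,6-lutidine, CH2Cl2, 0 °C → rt
Reagents that add atoms: tert-butyldimethylsilyl triflate, CC(C)(C)[Si](C)(C)OS(=O)(=O)C(F)(F)F
Why: Silyl ether formation on the hindered tertiary alcohol with a silyl triflate gives a C1 ether that should withstand the acid, organometallic and Lewis acid steps ahead and that later screens the neighbouring C9 oxygen, with no stereocenter touched.

Step 3
Reactants: 4 silyl ether acetonide
Product: 5 2-[(1S,4R,5R)-1-(tert-butyldimethylsilyloxy)-4,5-dihydroxycyclopent-2-en-1-yl]acetonitrile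
Conditions: AcOH/H2O (4:1), 50 °C
Reagents that add atoms: none
Why: Acid-catalysed acetal hydrolysis should free the cis C9/C6 diol while the hindered tertiary silyl ether and the nitrile, both much slower to react in aqueous acetic acid, stay in place, with no stereocenter touched.

Step 4
Reactants: 5 diol
Product: 6 2-[(1S,4R,5R)-1-(tert-butyldimethylsilyloxy)-5-hydroxy-4-methoxycyclopent-2-en-1-yl]acetonitrile
Conditions: Me3OBF4, 1,8-bis(dimethylamino)naphthalene, CH2Cl2, 0 °C → rt
Reagents that add atoms: trimethyloxonium tetrafluoroborate, C[O+](C)C.F[B-](F)(F)F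
Why: O-Methylation of a neutral alcohol with an oxonium salt (no alkoxide, hence no silyl migration) should select the allylic C6 hydroxyl because the C9 hydroxyl sits beside the bulky cis C1 silyl ether, with no stereocenter touched.

Step 5
Reactants: 6 methyl ether alcohol
Product: 7 2-[(1S,4R)-1-(tert-butyldimethylsilyloxy)-4-methoxy-5-oxocyclopent-2-en-1-yl]acetonitrile
Conditions: Dess–Martin periodinane, NaHCO3, CH2Cl2, 0 °C → rt
Reagents that add atoms: none
Why: Dess–Martin oxidation of the one remaining secondary alcohol under buffered, nearly neutral conditions should give the C9 ketone without enolising C6 or drawing the C7=C8 bond into conjugation, and the ketone is used without storage.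

Step 6
Reactants: 7 ketone; 8 vinylmagnesium bromide
Product: 9 2-[(1S,4R,5R)-1-(tert-butyldimethylsilyloxy)-5-ethenyl-5-hydroxy-4-methoxycyclopent-2-en-1-yl]acetonitrile
Conditions: CeCl3 (anhydrous), 8, THF, −78 °C
Reagents that add atoms: none
Why: Organocerium addition to a ketone uses a nucleophilic but barely basic vinyl reagent that should add to the enolisable ketone instead of removing C6–H, and attack from the β face, anti to the C1–OTBS and C6–OMe groups on both flanking carbons, sets C9 with its hydroxyl cis to these oxygens and the vinyl carbon C5 cis to the C2 arm.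

Step 7
Reactants: 9 vinyl carbinol nitrile
Product: 11 2-[(1S,4R,5R)-1-(tert-butyldimethylsilyloxy)-5-ethenyl-5-hydroxy-4-methoxycyclopent-2-en-1-yl]acetaldehyde, via aldimine 10 (not isolated)
Conditions: i-Bu2AlH, CH2Cl2, −78 °C; then aq. potassium sodium tartrate, rt
Reagents that add atoms: water, O
Why: Partial reduction of a nitrile with i-Bu2AlH stops at the N-aluminated aldimine at low temperature (one further equivalent is taken by the C9 hydroxyl) and hydrolysis on work-up gives the C3 aldehyde, with no stereocenter touched.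

Step 8
Reactants: 11 aldehyde; 12 (S)-2-methylpropane-2-sulfinamide
Product: 13 (S,E)-N-[2-[(1S,4R,5R)-1-(tert-butyldimethylsilyloxy)-5-ethenyl-5-hydroxy-4-methoxycyclopent-2-en-1-yl]ethylidene]-2-methylpropane-2-sulfinamide
Conditions: 12, Ti(OEt)4, THF, rt
Reagents that add atoms: none
Why: Condensation of an aldehyde with a sulfinamide (N-sulfinyl imine formation) is driven by Ti(OEt)4 as Lewis acid and water scavenger, gives the E-aldimine, leaves the tertiary alcohol alone and carries the sulfur stereocenter of 12 over unchanged.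

Step 9
Reactants: 13 N-sulfinyl aldimine; 8 vinylmagnesium bromide
Product: 14 (S)-N-[(2S)-1-[(1S,4R,5R)-1-(tert-butyldimethylsilyloxy)-5-ethenyl-5-hydroxy-4-methoxycyclopent-2-en-1-yl]but-3-en-2-yl]-2-methylpropane-2-sulfinamide
Conditions: 8 (excess), CH2Cl2, −78 → −40 °C
Reagents that add atoms: none
Why: Grignard addition to an N-tert-butanesulfinyl aldimine in a non-coordinating solvent runs through a six-membered chelate with magnesium held by the sulfinyl oxygen, so the (S)-sulfinyl group should steer the vinyl group (C4) to the imine face that gives the S configuration at C3 (reagent control), the extra reagent being used by the free C9 hydroxyl.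

Step 10
Reactants: 14 allylic sulfinamide; 15 (E)-dodec-2-enoic acid
Product: 17 (2E)-N-[(2S)-1-[(1S,4R,5R)-1-(tert-butyldimethylsilyloxy)-5-ethenyl-5-hydroxy-4-methoxycyclopent-2-en-1-yl]but-3-en-2-yl]dodec-2-enamide, via amine hydrochloride 16 (not isolated)
Conditions: HCl (4 M in dioxane), MeOH, 0 °C; evaporate; then 15, EDC·HCl, HOBt, i-Pr2NEt, CH2Cl2, 0 °C → rt
Reagents that add atoms: none
Why: Acid solvolysis of the N–S bond followed by carbodiimide amide coupling installs the side chain, the short cold acid treatment sparing the tertiary silyl ether and the tertiary alcohols remaining unacylated, with C3 untouched.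

Step 11
Reactants: 17 amide with two terminal vinyl groups
Product: 18 cis-fused hydrindadiene amide (C4=C5 and C7=C8; C1–OTBS/C9–OH/C6–OMe/C3–NH all α)
Conditions: second-generation Grubbs catalyst, (H2IMes)(PCy3)Cl2Ru=CHPh (cat.), CH2Cl2 (dilute), 40 °C
Reagents that add atoms: none
Why: Ring-closing olefin metathesis of the two terminal vinyl groups, held on the same face by C3–C2–C1–C9, should close six-membered ring A at C4=C5 with loss of ethylene, the hindered ring alkene and the conjugated enamide alkene being poor partners, with no stereocenter touched.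

Step 12
Reactants: 18 hydrindadiene amide
Product: 19 α-C4–C5 epoxide of 18 (epoxide syn to C9–OH)
Conditions: VO(acac)2 (cat.), t-BuOOH, CH2Cl2, 0 °C → rt
Reagents that add atoms: tert-butyl hydroperoxide, CC(C)(C)OO
Why: Vanadium-catalysed hydroxyl-directed epoxidation of an allylic alcohol should deliver oxygen to C4=C5 from the face of the tertiary C9 hydroxyl, which is also the convex face of the cis-fused bicycle, setting C4 and C5 syn to C9–OH while the merely homoallylic, electron-poor C7=C8 bond and the enamide are left.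

Step 13
Reactants: 19 epoxy alcohol
Product: 20 (2E)-N-[1-(tert-butyldimethylsilyloxy)-4-hydroxy-6-methoxy-9-oxobicyclo[3.3.1]non-7-en-3-yl]dodec-2-enamide (4-OH axial on ring A and anti to C5–C6)
Conditions: BF3·OEt2 (2.5 equiv), CH2Cl2, −78 → −20 °C
Reagents that add atoms: none
Why: Coordination of BF3 to the oxirane oxygen weakens the C5–O bond, and in the same event the C9–C6 σ bond lying antiperiplanar to it moves to C5 while the C9 oxygen closes to the carbonyl and gives up its proton, a concerted 1,2-carbon shift. The closest known reaction type is the Lewis acid semipinacol rearrangement of 2,3-epoxy alcohols, used here in its ring-enlarging form. Ring B (C1, C9, C5, C6, C7, C8) is closed by one-carbon expansion of the cyclopentene through this shift and not by an end-to-end cyclisation, and ring A is kept as it is. The one new stereocenter, C5, is controlled by the substrate: C6 arrives on the face opposite the departing oxygen (inversion at C5, retention at C6), so C5–H ends on the former epoxide face and the C4 hydroxyl, which keeps the epoxide configuration, becomes axial and anti to C5–C6. The step needs C6 to move instead of C1 or hydride; the syn relation of C9–OH and epoxide set in step 12 leaves only the exocyclic C9–C6 bond anti to C5–O (the C9–C1 bond belongs to ring A and stays gauche), and C6 is allylic and carries a donor oxygen. The C1 silyl ether blocks an acyloin shift of the product, and loss of water from the β-hydroxy ketone is barred because the enone would need a bridgehead double bond.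

Step 14
Reactants: 20 bicyclic silyl ether
Product: 21 (2E)-N-[1,4-dihydroxy-6-methoxy-9-oxobicyclo[3.3.1]non-7-en-3-yl]dodec-2-enamide (configuration as in 20)
Conditions: HF·pyridine, pyridine, THF, 0 °C → rt
Reagents that add atoms: none
Why: Fluoride-mediated silyl ether cleavage under mildly acidic conditions should free the exposed bridgehead C1 hydroxyl without the base that could open the β-hydroxy ketone by retro-aldol reaction, with no stereocenter touched.

Step 15
Reactants: 21 bicyclic enone diol
Product: 22 CNP0137540.1, (2E)-N-[(1S,3S,4R,5S,6S,7S,8S)-7,8-epoxy-1,4-dihydroxy-6-methoxy-9-oxobicyclo[3.3.1]nonan-3-yl]dodec-2-enamide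
Conditions: dimethyldioxirane, acetone, 0 °C
Reagents that add atoms: dimethyldioxirane, CC1(C)OO1
Why: Dioxirane epoxidation of the isolated C7=C8 bond under neutral conditions should take place on the exo face (the side of the C9 bridge), since the endo face is covered by ring A and the adjacent C1 hydroxyl can hydrogen-bond to the oxidant, which sets C7 and C8, while the electron-poor enamide alkene reacts far more slowly and a dioxirane does not effect Baeyer–Villiger oxidation of the ketone.

**Compound list**

1 | (3aR,6aR)-2,2-dimethyl-3a,6a-dihydro-4H-cyclopenta[d][1,3]dioxol-4-one | O=C1C=C[C@H]2OC(C)(C)O[C@@H]12 | starting material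
2 | acetonitrile | CC#N | starting material
3 | 2-[(3aR,4S,6aR)-4-hydroxy-2,2-dimethyl-3a,6a-dihydro-4H-cyclopenta[d][1,3]dioxol-4-yl]acetonitrile (C1–OH cis to both dioxolane oxygens) | N#CC[C@]1(O)C=C[C@H]2OC(C)(C)O[C@@H]12 | intermediate
4 | 2-[(3aR,4S,6aR)-4-(tert-butyldimethylsilyloxy)-2,2-dimethyl-3a,6a-dihydro-4H-cyclopenta[d][1,3]dioxol-4-yl]acetonitrile | N#CC[C@]1(O[Si](C)(C)C(C)(C)C)C=C[C@H]2OC(C)(C)O[C@@H]12 | intermediate
5 | 2-[(1S,4R,5R)-1-(tert-butyldimethylsilyloxy)-4,5-dihydroxycyclopent-2-en-1-yl]acetonitrile (three oxygens cis) | N#CC[C@]1(O[Si](C)(C)C(C)(C)C)C=C[C@@H](O)[C@H]1O | intermediate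
6 | 2-[(1S,4R,5R)-1-(tert-butyldimethylsilyloxy)-5-hydroxy-4-methoxycyclopent-2-en-1-yl]acetonitrile | N#CC[C@]1(O[Si](C)(C)C(C)(C)C)C=C[C@@H](OC)[C@H]1O | intermediate
7 | 2-[(1S,4R)-1-(tert-butyldimethylsilyloxy)-4-methoxy-5-oxocyclopent-2-en-1-yl]acetonitrile | N#CC[C@]1(O[Si](C)(C)C(C)(C)C)C=C[C@@H](OC)C1=O | intermediate
8 | vinylmagnesium bromide | C=C[Mg]Br | starting material
9 | 2-[(1S,4R,5R)-1-(tert-butyldimethylsilyloxy)-5-ethenyl-5-hydroxy-4-methoxycyclopent-2-en-1-yl]acetonitrile (C9–OH cis to OTBS and OMe) | N#CC[C@]1(O[Si](C)(C)C(C)(C)C)C=C[C@@H](OC)[C@]1(O)C=C | intermediate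
10 | aldimine of 11 (N-aluminated in the flask; drawn as the N–H imine) | N=CC[C@]1(O[Si](C)(C)C(C)(C)C)C=C[C@@H](OC)[C@]1(O)C=C | intermediate
11 | 2-[(1S,4R,5R)-1-(tert-butyldimethylsilyloxy)-5-ethenyl-5-hydroxy-4-methoxycyclopent-2-en-1-yl]acetaldehyde | O=CC[C@]1(O[Si](C)(C)C(C)(C)C)C=C[C@@H](OC)[C@]1(O)C=C | intermediate
12 | (S)-2-methylpropane-2-sulfinamide | CC(C)(C)[S@](=O)N | starting material
13 | (S,E)-N-sulfinyl aldimine of 11 | CC(C)(C)[S@](=O)/N=C/C[C@]1(O[Si](C)(C)C(C)(C)C)C=C[C@@H](OC)[C@]1(O)C=C | intermediate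
14 | (S)-N-[(2S)-1-(cyclopentenyl)but-3-en-2-yl]-2-methylpropane-2-sulfinamide (cyclopentenyl as in 9; C3 is S) | CC(C)(C)[S@](=O)N[C@H](C=C)C[C@]1(O[Si](C)(C)C(C)(C)C)C=C[C@@H](OC)[C@]1(O)C=C | intermediate
15 | (E)-dodec-2-enoic acid | CCCCCCCCC/C=C/C(=O)O | starting material
16 | (2S)-1-(cyclopentenyl)but-3-en-2-amine hydrochloride | N[C@H](C=C)C[C@]1(O[Si](C)(C)C(C)(C)C)C=C[C@@H](OC)[C@]1(O)C=C.Cl | intermediate
17 | (2E)-N-[(2S)-1-[(1S,4R,5R)-1-(tert-butyldimethylsilyloxy)-5-ethenyl-5-hydroxy-4-methoxycyclopent-2-en-1-yl]but-3-en-2-yl]dodec-2-enamide | CCCCCCCCC/C=C/C(=O)N[C@H](C=C)C[C@]1(O[Si](C)(C)C(C)(C)C)C=C[C@@H](OC)[C@]1(O)C=C | intermediate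
18 | cis-fused hydrindadiene amide: C1–OTBS, C9–OH, C6–OMe and C3–NH all α; alkenes C4=C5 and C7=C8 | CCCCCCCCC/C=C/C(=O)N[C@H]1C[C@]2(O[Si](C)(C)C(C)(C)C)C=C[C@@H](OC)[C@]2(O)C=C1 | intermediate
19 | α-C4–C5 epoxide of 18, epoxide oxygen syn to C9–OH (semipinacol precursor) | CCCCCCCCC/C=C/C(=O)N[C@H]1C[C@]2(O[Si](C)(C)C(C)(C)C)C=C[C@@H](OC)[C@]2(O)[C@H]3O[C@@H]13 | intermediate
20 | (2E)-N-[1-(tert-butyldimethylsilyloxy)-4-hydroxy-6-methoxy-9-oxobicyclo[3.3.1]non-7-en-3-yl]dodec-2-enamide; 4-OH axial and cis to equatorial 3-NH, 6-OMe on the C9 side of ring B | CCCCCCCCC/C=C/C(=O)N[C@H]1C[C@@]2(O[Si](C)(C)C(C)(C)C)C(=O)[C@@H]([C@H]1O)[C@H](OC)C=C2 | intermediate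
21 | C1 alcohol of 20 | CCCCCCCCC/C=C/C(=O)N[C@H]1C[C@@]2(O)C(=O)[C@@H]([C@H]1O)[C@H](OC)C=C2 | intermediate
22 | CNP0137540.1, (2E)-N-[(1S,3S,4R,5S,6S,7S,8S)-7,8-epoxy-1,4-dihydroxy-6-methoxy-9-oxobicyclo[3.3.1]nonan-3-yl]dodec-2-enamide (exo epoxide) | CCCCCCCCC/C=C/C(=O)N[C@H]1C[C@@]2(O)C(=O)[C@@H]([C@H]1O)[C@H](OC)[C@@H]1O[C@@H]12 | target

**Step count and risk**

Total steps: 15. Longest linear sequence: 15 steps (1 → 22).

Steps most likely to fail:

1. Step 13. What may go wrong: the activated epoxide is opened by fluoride from the Lewis acid, or ionises with a hydride shift before C6 moves, or the amide ties up the Lewis acid and the forcing then needed strips the C1 silyl ether. The fallback sets out from 19 and returns at 20. The C9 hydroxyl is capped (Me3SiOTf, 2,6-lutidine, CH2Cl2, −78 °C) to give the C9 trimethylsilyl ether F1, which is rearranged with TiCl4 in CH2Cl2 at −78 °C. In this silyl ether variant of the semipinacol rearrangement, chloride takes silicon off the carbinol oxygen as C6 migrates and no fluoride is present; aqueous work-up frees the C4 hydroxyl of 20.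

2. Step 6. What may go wrong: deprotonation at C6 of the β,γ-unsaturated α-methoxy ketone instead of addition, with loss of the C6 configuration or migration of the ring double bond into conjugation. The fallback sets out from 7 and returns at 9. Ethynylmagnesium bromide with CeCl3 (THF, −78 °C), a far weaker base and a slimmer nucleophile, should give the C9 ethynyl carbinol F2 with the same β-face preference. Lindlar semihydrogenation (H2, Pd/CaCO3 poisoned with Pb(OAc)2, quinoline) then turns the alkyne into the vinyl group of 9.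

3. Step 4. What may go wrong: methylation at the C9 hydroxyl or at both hydroxyls. The fallback sets out from 5 and returns at 6, and tells the two hydroxyls apart by oxidation state, not by hindrance. MnO2 (CH2Cl2) oxidises only the allylic C6 alcohol to the enone F3. The C9 hydroxyl is capped (Et3SiOTf, 2,6-lutidine) as the triethylsilyl ether F4. Luche reduction (NaBH4, CeCl3·7H2O, MeOH) returns the all-cis C6 alcohol F5 by hydride attack anti to the C9 silyl ether. The single free hydroxyl is methylated (Me3OBF4, 1,8-bis(dimethylamino)naphthalene) to the methyl ether F6. The secondary triethylsilyl ether is then removed with AcOH/THF/H2O beside the tertiary TBS ether to reach 6.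

Further compounds
F1 | step 13 | C9 trimethylsilyl ether of epoxy alcohol 19 | CCCCCCCCC/C=C/C(=O)N[C@H]1C[C@]2(O[Si](C)(C)C(C)(C)C)C=C[C@@H](OC)[C@]2(O[Si](C)(C)C)[C@H]3O[C@@H]13
F2 | step 6 | 2-[1-(tert-butyldimethylsilyloxy)-5-ethynyl-5-hydroxy-4-methoxycyclopent-2-en-1-yl]acetonitrile (configuration as in 9) | N#CC[C@]1(O[Si](C)(C)C(C)(C)C)C=C[C@@H](OC)[C@]1(O)C#C
F3 | step 4 | 2-[1-(tert-butyldimethylsilyloxy)-5-hydroxy-4-oxocyclopent-2-en-1-yl]acetonitrile (C6 ketone, C9–OH cis to OTBS) | N#CC[C@]1(O[Si](C)(C)C(C)(C)C)C=CC(=O)[C@H]1O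
F4 | step 4 | C9 triethylsilyl ether of F3 | N#CC[C@]1(O[Si](C)(C)C(C)(C)C)C=CC(=O)[C@H]1O[Si](CC)(CC)CC
F5 | step 4 | 2-[1-(tert-butyldimethylsilyloxy)-4-hydroxy-5-(triethylsilyloxy)cyclopent-2-en-1-yl]acetonitrile (three oxygens cis) | N#CC[C@]1(O[Si](C)(C)C(C)(C)C)C=C[C@@H](O)[C@H]1O[Si](CC)(CC)CC
F6 | step 4 | C6 methyl ether of F5 | N#CC[C@]1(O[Si](C)(C)C(C)(C)C)C=C[C@@H](OC)[C@H]1O[Si](CC)(CC)CC
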